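**Numbering key** (full names and SMILES are in the compound list): 1 phloroglucinol; 2 bis-MOM phenol; 3 bromophenol; 4 silyl ether; 5 aryllithium; 6 lithium silylphenoxide; 7 silylaryl triflate (aryne precursor); 8 3,4-bis(benzyloxy)benzaldehyde; 9 dibromoalkene; 10 lithium acetylide; 11 lithium propiolate; 12 arylpropiolic acid; 13 aryne; 14 ortho-hydroxyaryl ynone; 15 flavone from the key step; 16 8-iodoflavone; 17 8-benzyloxyflavone; 18 5,7-diol; 19 protected 7-sulfate; 20 target.

## Analysis of the target

8-Hydroxyluteolin 7-sulfate (20) is a flavone: a benzo ring A fused to a γ-pyranone ring C (O1, C2, C3, C4=O, C4a, C8a), with a catechol ring B on C2. It has no stereocenter, so every problem is one of regiochemistry among oxygen atoms. Ring A is substituted on five of its six carbons: C4a (bearing the C4 carbonyl), C5 (OH), C7 (OSO3H), C8 (OH) and C8a (O1); only C6 carries hydrogen. The sensitive groups are the aryl sulfate monoester (lost in acid, incompatible with Lewis-acidic ether cleavage), the 5,8-dihydroxy para-hydroquinone and the ring B catechol (both oxidised by air in base), and the C2=C3 enone (adds nucleophiles, and ring C opens in hot alkali). The difficulty is to tell five phenolic oxygens apart so that only O7 is sulfated, to bring the sulfate in late, and to remove every other protecting group afterwards under neutral conditions. The strategy rests on one feature: C8a and C4a are adjacent ring A carbons carrying an oxygen (O1) and an acyl carbon (C4), which is the pair an aryne acquires when it inserts into the C–O bond of a carboxylic acid. The oxygen on C5, next to C4a, then polarises the aryne, provided that C8 still carries hydrogen at that stage.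

## Retrosynthetic reasoning

20 to 19. The last bonds cut are the three benzyl C–O bonds at O8, O3' and O4'. Benzyl is chosen because hydrogenolysis is neutral and leaves an aryl sulfate salt, the enone and the free phenols untouched. The forward step must remove three ethers, one of them hindered, without reducing C2=C3.

19 to 18. The O7–S bond is cut next. In 18 only two hydroxyls are free, and the one on C5 is held in a hydrogen bond to the C4 carbonyl, so sulfation should fall on O7 alone. The O5/O7 differentiation therefore comes from the molecule itself and not from two different protecting groups.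

18 to 17, 16 and 15. The two methoxymethyl (MOM) acetals on O5 and O7 are cut together; mild acid removes them and leaves benzyl ethers. The C8–O bond of 17 is then cut back to the aryl iodide 16, and the C8–I bond back to 15. The C8 oxygen is introduced after ring construction because an aryne flanked by oxygen on both sides would have no bias for the key addition. In 15, C8 is the most accessible activated position of ring A, so iodination followed by copper-catalysed etherification can install O8 directly as its benzyl ether.

15 to 7 and 12 (through 13 and 14). This is the central disconnection: C8a–O1, C4a–C4 and O1–C2 are cut, which removes ring C and separates the molecule into a ring A aryne 13 and the three-carbon acid 12 that carries ring B. Cutting here and not at the usual diketone stage avoids a preformed ortho-hydroxyacetophenone and joins the two halves in the ring-forming step. Forward, the acid oxygen must end on the future C8a and the acyl carbon on the future C4a, and the phenoxide of 14 must close in the six-membered mode.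

7 to 4, 3, 2 and 1. The silyl triflate 7 is traced to the lithium phenoxide 6, which arises from aryllithium 5 by oxygen-to-carbon silyl migration, and so to the silyl ether 4 of bromophenol 3. Compound 3 comes from 2 by ortho bromination, and 2 from 1 by twofold acetalisation. The two ether groups of 2 are deliberately identical, because that makes its two ortho positions the same carbon by symmetry. A phenol with two different ethers would give two ortho-brominated isomers, and hence two arynes, that no reagent could tell apart.

12 to 9 and 8. The C–CO2H bond of 12 is cut to the lithium acetylide 10 (carboxylated to 11), and the alkyne to dibromoalkene 9, a one-carbon homologation of the commercial aldehyde 8. This puts ring B, already benzyl-protected, into the acid partner in two steps.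

## Alternatives that were turned down

Alternative 1: Ring A is removed completely by cutting C5–C6, C7–C8 and C8–C8a, so that rings C and B form the scaffold. Forward, the chromium carbene complex A1 would be heated with the silyloxyalkyne A2. In A1 the carbene carbon sits on the pyranone carbon that becomes C4a and already carries the future O5 as a benzyloxy group. Alkyne insertion, CO insertion and electrocyclisation (Dötz benzannulation) would give phenol A3.
- For: A3 leaves the key step with all three ring A oxygens in place and differentiated (O5 benzylated, O7 silylated, O8 free). On this point it is clearly stronger than the chosen route, which needs steps 8 to 10 to reach the comparable diol 18.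
- Against: A1 requires a pyranone metalated next to its carbonyl, which competes with conjugate addition and ring opening of the vinylogous ester. The acylchromate must then be O-benzylated, which is much less routine than methylation. The carbene sits on an electron-poor, chelating heterocycle, where benzannulation competes with five-ring and furan formation. A3 is a para-hydroquinone monoether that oxidises easily on decomplexation, and chromium is stoichiometric.
- Comparison: the chosen route gives up delivery of O8 with the ring. In exchange it uses two partners (7 and 12) that are each a few robust steps from commodity chemicals, and a metal-free key step of an established type.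

Alternative 2: Ring A is again built on the finished pyranone, the decisive cut being C4a–C5. Forward, heating the racemic hydroxycyclobutenone A4 would open the four-membered ring to a dienylketene, which closes by a six-electron electrocyclisation onto the pyranone double bond and tautomerises to hydroquinone A5 (Moore rearrangement).
- For: O5 and O8 arrive with the ring, O7 comes with its own oxidatively removable 4-methoxybenzyl group, no metal is needed, and the regiochemistry is fixed by the connectivity of A4. On the oxygenation pattern it is stronger than the chosen route.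
- Against: A4 requires a pyranone carbanion at the carbon next to the ring oxygen, a poorly behaved nucleophile. It also requires a mono-alkoxy cyclobutenedione whose two carbonyls must be distinguished in the addition. The thermolysis exposes a tertiary allylic alcohol and an acid-sensitive ether to prolonged heating. A5 is an air-sensitive para-hydroquinone whose O8 must still be benzylated selectively.
- Comparison: here the uncertainty sits in making the precursor A4, before the key step can be tried. The chosen route has simple, well-precedented precursors and concentrates its risk in one step.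

Alternative 3: Only O1–C8a is cut, so the carbon skeleton is that of the 1,3-diketone A6. Forward, (NH4)2Ce(NO3)6, a tetravalent cerium oxidant, would convert the para-dimethoxy ring of A6 into an acylquinone. The enol oxygen of the diketone would add to the quinone carbon next to the acyl group (C8a), and a dithionite work-up would deliver hydroquinone A7.
- For: A6 is accessible by classical Claisen-type chemistry, and A7 needs only O8-benzylation, deallylation, sulfation and hydrogenolysis. In step count after the key step and in predictability of the precursor synthesis it is at least as strong as the chosen route, probably stronger.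
- Against: the oxidant meets an enolisable 1,3-diketone (which tetravalent cerium oxidises to radicals), the electron-rich bis(benzyloxy) ring B and an allyl ether in the same molecule. Which two alkoxy groups of ring A are expelled (para-quinone or ortho-quinone) is not guaranteed, and A7 is easily over-oxidised.
- Comparison: the chosen route forms ring C under basic, non-oxidising conditions that cannot touch ring B or the protecting groups, and it is convergent. It pays for this with the late C8 functionalisation.

Key step: step 7

Assumption: the target is drawn as the free hydrogen sulfate. The sulfate would be carried through steps 11 and 12 as its sodium salt for stability and converted to the drawn acid form by a brief cold cation exchange at the end; 19 and 20 are written in the neutral acid form.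

## Route

Step 1
Reactants: 1 phloroglucinol
Product: 2 3,5-bis(methoxymethoxy)phenol
Conditions: MOMCl (2.1 equiv), i-Pr2NEt, CH2Cl2–DMF, 0 °C → rt
Reagents that add atoms: chloromethyl methyl ether, COCCl
Why: O-alkylation of the phenol with an α-chloro ether (acetal formation); the three hydroxyls are equivalent, so the only issue is the degree of alkylation. With two equivalents the bis-ether should be the main component of a statistical mixture, separable by chromatography from the mono- and tris-ethers; the mono-ether can be resubmitted.

Step 2
Reactants: 2 3,5-bis(methoxymethoxy)phenol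
Product: 3 2-bromo-3,5-bis(methoxymethoxy)phenol
Conditions: NBS (1.0 equiv), CH2Cl2, −78 → −20 °C
Reagents that add atoms: N-bromosuccinimide, O=C1CCC(=O)N1Br
Why: Electrophilic aromatic bromination; attack should go ortho to the free hydroxyl (hydrogen-bonded delivery, and less crowded than C4 between two acetal ethers). Because the two ortho positions of 2 are equivalent, one monobromide results; low temperature and one equivalent limit a second bromination.

Step 3
Reactants: 3 2-bromo-3,5-bis(methoxymethoxy)phenol
Product: 4 [2-bromo-3,5-bis(methoxymethoxy)phenoxy]trimethylsilane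
Conditions: HMDS, THF, 70 °C; evaporate
Reagents that add atoms: hexamethyldisilazane, C[Si](C)(C)N[Si](C)(C)C
Why: O-silylation of a phenol with a silazane; only ammonia is released, so the moisture-sensitive silyl ether can be used crude after evaporation.

Step 4
Reactants: 4 [2-bromo-3,5-bis(methoxymethoxy)phenoxy]trimethylsilane
Product: 7 3,5-bis(methoxymethoxy)-2-(trimethylsilyl)phenyl trifluoromethanesulfonate, via 2-lithioaryl silyl ether 5 (not isolated), via lithium 2-silylphenoxide 6 (not isolated)
Conditions: n-BuLi (1.1 equiv), THF, −78 °C; then Tf2O, −78 °C → rt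
Reagents that add atoms: trifluoromethanesulfonic anhydride, O=S(=O)(OS(=O)(=O)C(F)(F)F)C(F)(F)F
Why: Bromine–lithium exchange gives 5, which undergoes the 1,3 oxygen-to-carbon silyl shift (retro-Brook rearrangement) to phenoxide 6, and this is trapped as the triflate; this is the standard entry to ortho-silylaryl triflates. Exchange at −78 °C is faster than acetal-directed ring lithiation, and the phenoxide reacts with Tf2O before the acetals can.

Step 5
Reactants: 8 3,4-bis(benzyloxy)benzaldehyde
Product: 9 1,2-bis(benzyloxy)-4-(2,2-dibromoethenyl)benzene
Conditions: CBr4, PPh3, CH2Cl2, 0 °C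
Reagents that add atoms: carbon tetrabromide, BrC(Br)(Br)Br
Why: First stage of the Corey–Fuchs sequence: the dibromomethylene ylide formed from CBr4 and PPh3 olefinates the aldehyde in a Wittig-type reaction; benzyl ethers are inert.

Step 6
Reactants: 9 1,2-bis(benzyloxy)-4-(2,2-dibromoethenyl)benzene
Product: 12 3-[3,4-bis(benzyloxy)phenyl]prop-2-ynoic acid, via lithium arylacetylide 10 (not isolated), via lithium arylpropiolate 11 (not isolated)
Conditions: n-BuLi (2.2 equiv), THF, −78 °C; CO2, −78 °C → rt; aq. HCl
Reagents that add atoms: carbon dioxide, O=C=O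
Why: Second stage of the Corey–Fuchs sequence: exchange and elimination give acetylide 10, which is carboxylated to 11 and protonated on work-up. At −78 °C the benzyl ethers should not be metalated.

Step 7
Reactants: 7 3,5-bis(methoxymethoxy)-2-(trimethylsilyl)phenyl trifluoromethanesulfonate; 12 3-[3,4-bis(benzyloxy)phenyl]prop-2-ynoic acid
Product: 15 2-[3,4-bis(benzyloxy)phenyl]-5,7-bis(methoxymethoxy)-4H-chromen-4-one, via 3,5-bis(methoxymethoxy)benzyne 13 (not isolated), via ortho-hydroxyaryl ynone 14 (not isolated)
Conditions: CsF (4 equiv), THF, 125 °C, sealed tube (7 in 1.5-fold excess)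
Reagents that add atoms: none
Why: Fluoride attacks silicon in 7 and triflate leaves, releasing aryne 13; the cesium carboxylate of 12 adds through oxygen to the aryne carbon remote from the flanking acetal ether, because that oxygen substituent withdraws inductively, distorts the aryne and stabilises the aryl anion on the carbon next to it. The anion attacks the ester carbonyl just formed, giving a four-membered alkoxide that collapses with C–O cleavage to the ortho-acyl phenoxide of 14; the net result is insertion of the aryne into the acid C–O bond, the known fluoride-triggered reaction of carboxylic acids with arynes (an intramolecular anionic acyl shift of the Fries type). The phenoxide then adds to the β-carbon of the ynone in a 6-endo-dig oxa-Michael closure of ring C, and protonation gives flavone 15, the outcome known for arylpropiolic acids. C8a–O1, C4a–C4 and O1–C2 are formed in one operation and no stereocenter arises. Two selectivities are needed. The first is oxygen on the future C8a and acyl on the future C4a, secured by the oxygen substituent at the future C5 and by the hydrogen at the future C8, which leaves the other aryne flank without a competing director. The second is endo over 5-exo closure, favoured because the endo mode is the conjugate addition and leads to the aromatic pyranone under hot, reversible conditions. Aprotic THF is chosen so that the aryl anion is not protonated before it transfers the acyl group, and excess CsF keeps the medium basic, which protects the acetals.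

Step 8
Reactants: 15 2-[3,4-bis(benzyloxy)phenyl]-5,7-bis(methoxymethoxy)-4H-chromen-4-one
Product: 16 2-[3,4-bis(benzyloxy)phenyl]-8-iodo-5,7-bis(methoxymethoxy)-4H-chromen-4-one
Conditions: NIS (1.05 equiv), DMF, rt → 50 °C, dark
Reagents that add atoms: N-iodosuccinimide, O=C1CCC(=O)N1I
Why: Electrophilic aromatic iodination; ring A with three oxygen donors is far more nucleophilic than ring B (conjugated to the enone) or C3. With O5 etherified, attack is expected at C8 (para to O5, flanked by one acetal ether and the ring oxygen) and not at C6 (between two acetal ethers). Neutral conditions spare the acetals.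

Step 9
Reactants: 16 2-[3,4-bis(benzyloxy)phenyl]-8-iodo-5,7-bis(methoxymethoxy)-4H-chromen-4-one
Product: 17 8-(benzyloxy)-2-[3,4-bis(benzyloxy)phenyl]-5,7-bis(methoxymethoxy)-4H-chromen-4-one
Conditions: BnOH (4 equiv), CuI (10 mol %), 3,4,7,8-tetramethyl-1,10-phenanthroline (20 mol %), Cs2CO3, toluene, 110 °C
Reagents that add atoms: benzyl alcohol, OCc1ccccc1
Why: Ullmann-type copper-catalysed C–O coupling of an aryl iodide with a primary alcohol, the ligand-accelerated form of the copper/alkoxide displacement long used on 6- and 8-haloflavones. It installs O8 directly as the benzyl ether that leaves in the last step, and carbonate in toluene avoids the hot hydroxide that would open ring C.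

Step 10
Reactants: 17 8-(benzyloxy)-2-[3,4-bis(benzyloxy)phenyl]-5,7-bis(methoxymethoxy)-4H-chromen-4-one
Product: 18 8-(benzyloxy)-2-[3,4-bis(benzyloxy)phenyl]-5,7-dihydroxy-4H-chromen-4-one
Conditions: 3 M aq. HCl, MeOH–THF, 50 °C
Reagents that add atoms: none
Why: Acid-catalysed acetal cleavage removes both MOM groups (the one on O5, next to the carbonyl, first). Benzyl ethers and the flavone core are stable to dilute acid at this temperature, which is far below what a Wessely–Moser isomerisation would need.

Step 11
Reactants: 18 8-(benzyloxy)-2-[3,4-bis(benzyloxy)phenyl]-5,7-dihydroxy-4H-chromen-4-one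
Product: 19 8-(benzyloxy)-2-[3,4-bis(benzyloxy)phenyl]-5-hydroxy-4-oxo-4H-chromen-7-yl hydrogen sulfate
Conditions: SO3·pyridine (2 equiv), pyridine, rt → 40 °C; aq. NaHCO3 (isolated as the sodium salt)
Reagents that add atoms: sulfur trioxide–pyridine complex, O=S(=O)([O-])[n+]1ccccc1
Why: O-sulfation of a phenol with a sulfur trioxide–amine complex; the 7-OH is the most acidic hydroxyl of a flavone (vinylogous acid, para to the C4 carbonyl) and reacts. The 5-OH is locked in a hydrogen bond to the carbonyl and should stay free with a small excess of reagent.

Step 12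
Reactants: 19 8-(benzyloxy)-2-[3,4-bis(benzyloxy)phenyl]-5-hydroxy-4-oxo-4H-chromen-7-yl hydrogen sulfate
Product: 20 8-hydroxyluteolin 7-sulfate, 2-(3,4-dihydroxyphenyl)-5,8-dihydroxy-4-oxo-4H-chromen-7-yl hydrogen sulfate
Conditions: H2 (1 atm), Pd/C, MeOH–THF, rt, on the sodium salt; then H+ cation-exchange resin, 0 °C, freeze-dry
Reagents that add atoms: none
Why: Hydrogenolysis of the three benzyl ethers over Pd/C is neutral; the aryl sulfate salt and the C2=C3 bond should survive at 1 atm and rt. Work-up under inert gas protects the hydroquinone and catechol, and the cold acid exchange gives the form drawn.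

## Compound list

1 | phloroglucinol (benzene-1,3,5-triol) | Oc1cc(O)cc(O)c1 | starting material
2 | 3,5-bis(methoxymethoxy)phenol | COCOc1cc(O)cc(OCOC)c1 | intermediate
3 | 2-bromo-3,5-bis(methoxymethoxy)phenol | COCOc1cc(O)c(Br)c(OCOC)c1 | intermediate
4 | [2-bromo-3,5-bis(methoxymethoxy)phenoxy]trimethylsilane | COCOc1cc(O[Si](C)(C)C)c(Br)c(OCOC)c1 | intermediate
5 | [2,4-bis(methoxymethoxy)-6-(trimethylsilyloxy)phenyl]lithium | COCOc1cc(O[Si](C)(C)C)c([Li])c(OCOC)c1 | intermediate
6 | lithium 3,5-bis(methoxymethoxy)-2-(trimethylsilyl)phenoxide | COCOc1cc([O-])c([Si](C)(C)C)c(OCOC)c1.[Li+] | intermediate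
7 | 3,5-bis(methoxymethoxy)-2-(trimethylsilyl)phenyl trifluoromethanesulfonate | COCOc1cc(OS(=O)(=O)C(F)(F)F)c([Si](C)(C)C)c(OCOC)c1 | intermediate
8 | 3,4-bis(benzyloxy)benzaldehyde | O=Cc1ccc(OCc2ccccc2)c(OCc2ccccc2)c1 | starting material
9 | 1,2-bis(benzyloxy)-4-(2,2-dibromoethenyl)benzene | BrC(Br)=Cc1ccc(OCc2ccccc2)c(OCc2ccccc2)c1 | intermediate
10 | {[3,4-bis(benzyloxy)phenyl]ethynyl}lithium | [Li]C#Cc1ccc(OCc2ccccc2)c(OCc2ccccc2)c1 | intermediate
11 | lithium 3-[3,4-bis(benzyloxy)phenyl]prop-2-ynoate | [Li+].[O-]C(=O)C#Cc1ccc(OCc2ccccc2)c(OCc2ccccc2)c1 | intermediate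
12 | 3-[3,4-bis(benzyloxy)phenyl]prop-2-ynoic acid | OC(=O)C#Cc1ccc(OCc2ccccc2)c(OCc2ccccc2)c1 | intermediate
13 | 3,5-bis(methoxymethoxy)benzyne (1,2-didehydro-3,5-bis(methoxymethoxy)benzene) | COCOC1=CC(OCOC)=CC#C1 | intermediate
14 | 3-[3,4-bis(benzyloxy)phenyl]-1-[2-hydroxy-4,6-bis(methoxymethoxy)phenyl]prop-2-yn-1-one | O=C(C#Cc1ccc(OCc2ccccc2)c(OCc2ccccc2)c1)c1c(O)cc(OCOC)cc1OCOC | intermediate
15 | 2-[3,4-bis(benzyloxy)phenyl]-5,7-bis(methoxymethoxy)-4H-chromen-4-one | O=c1cc(-c2ccc(OCc3ccccc3)c(OCc3ccccc3)c2)oc2cc(OCOC)cc(OCOC)c12 | intermediate
16 | 2-[3,4-bis(benzyloxy)phenyl]-8-iodo-5,7-bis(methoxymethoxy)-4H-chromen-4-one | O=c1cc(-c2ccc(OCc3ccccc3)c(OCc3ccccc3)c2)oc2c(I)c(OCOC)cc(OCOC)c12 | intermediate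
17 | 8-(benzyloxy)-2-[3,4-bis(benzyloxy)phenyl]-5,7-bis(methoxymethoxy)-4H-chromen-4-one | O=c1cc(-c2ccc(OCc3ccccc3)c(OCc3ccccc3)c2)oc2c(OCc3ccccc3)c(OCOC)cc(OCOC)c12 | intermediate
18 | 8-(benzyloxy)-2-[3,4-bis(benzyloxy)phenyl]-5,7-dihydroxy-4H-chromen-4-one | O=c1cc(-c2ccc(OCc3ccccc3)c(OCc3ccccc3)c2)oc2c(OCc3ccccc3)c(O)cc(O)c12 | intermediate
19 | 8-(benzyloxy)-2-[3,4-bis(benzyloxy)phenyl]-5-hydroxy-4-oxo-4H-chromen-7-yl hydrogen sulfate | O=c1cc(-c2ccc(OCc3ccccc3)c(OCc3ccccc3)c2)oc2c(OCc3ccccc3)c(OS(=O)(=O)O)cc(O)c12 | intermediate
20 | 8-hydroxyluteolin 7-sulfate, 2-(3,4-dihydroxyphenyl)-5,8-dihydroxy-4-oxo-4H-chromen-7-yl hydrogen sulfate | O=c1cc(-c2ccc(O)c(O)c2)oc2c(O)c(OS(=O)(=O)O)cc(O)c12 | target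

## Step count and least certain steps

Total: 12 steps. Longest linear sequence: 10 steps (steps 1–4 and 7–12, from phloroglucinol); the acid arm (steps 5–6) joins at step 7.

Step 7 (key step). The most likely failure is protonation of the aryl anion before it transfers the acyl group, which stops the sequence at plain O-arylation of the acid. The HF and bifluoride formed from the acid and CsF are the proton source for this. Closure of the phenoxide in the 5-exo mode and thermal loss of CO2 from the propiolate are further risks at 125 °C.
Fallback (sets out from 2 and 9, returns at 15): 2 is iodinated ortho to the hydroxyl (NIS, CH2Cl2, −78 °C) to give 2-iodo-3,5-bis(methoxymethoxy)phenol F1. 9 is treated with n-BuLi as in step 6 but quenched with aqueous NH4Cl instead of CO2, giving 1,2-bis(benzyloxy)-4-ethynylbenzene F2. F1 and F2 are then joined under CO with PdCl2(dppf) (dppf = 1,1'-bis(diphenylphosphino)ferrocene) in Et2NH at 100–120 °C. This carbonylative Sonogashira coupling and annulation passes through 14, which the amine converts to an enaminone that closes only in the six-membered mode, giving 15.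

Step 2. Bromination may occur at C4 (between the two acetal ethers) or twice, because all three free positions of 2 are activated by three oxygen donors and the ortho preference rests only on sterics and hydrogen bonding.
Fallback (sets out from 2, returns at 7): the C–Si bond is made directly by carbamate-directed ortho-metalation. 2 with isopropyl isocyanate and Et3N gives 3,5-bis(methoxymethoxy)phenyl N-isopropylcarbamate F3. In situ N-silylation (TBSOTf, TMEDA), lithiation with n-BuLi/TMEDA at −78 °C and a TMSCl quench give 3,5-bis(methoxymethoxy)-2-(trimethylsilyl)phenyl N-isopropylcarbamate F4; lithiation should occur at the position flanked by the carbamate, the strongest director on the ring, and an acetal ether. Cleavage with Et2NH/DBU in MeCN at 40 °C and triflation of the phenoxide with PhNTf2 in the same flask give 7.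

Step 8. Iodination may fall partly on C6 or occur twice, because C6 and C8 are electronically similar and differ mainly in crowding.
Fallback (sets out from 15, returns at 18): the C8 oxygen is introduced by para-selective persulfate (Elbs) oxidation, whose position is fixed by a free 5-OH.
- 15 is deprotected (aq. HCl, MeOH–THF) to 2-[3,4-bis(benzyloxy)phenyl]-5,7-dihydroxy-4H-chromen-4-one F5.
- The acidic 7-OH is allylated (allyl bromide, K2CO3, acetone) to 7-(allyloxy)-2-[3,4-bis(benzyloxy)phenyl]-5-hydroxy-4H-chromen-4-one F6.
- K2S2O8 in aqueous KOH–pyridine at rt gives 7-(allyloxy)-2-[3,4-bis(benzyloxy)phenyl]-5-hydroxy-4-oxo-4H-chromen-8-yl hydrogen sulfate F7, which is not isolated. Hydrolysis with warm aqueous HCl/Na2SO3 gives 7-(allyloxy)-2-[3,4-bis(benzyloxy)phenyl]-5,8-dihydroxy-4H-chromen-4-one F8, the same structure as A7.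
- The free 8-OH is benzylated in preference to the chelated 5-OH (BnBr, K2CO3, acetone) to 7-(allyloxy)-8-(benzyloxy)-2-[3,4-bis(benzyloxy)phenyl]-5-hydroxy-4H-chromen-4-one F9.
- Deallylation with Pd(PPh3)4 and morpholine in THF gives 18.

Step 9. Reduction of the C–I bond may compete with coupling, because the iodide sits between two ortho substituents on an electron-rich ring and a copper benzyloxide can deliver hydride. Reversible alkoxide addition at C2 may also erode material.
Fallback (sets out from 16, returns at 17): borylation with HBpin, PdCl2(MeCN)2, 2-dicyclohexylphosphino-2',6'-dimethoxybiphenyl and Et3N in dioxane at 80 °C gives 2-[3,4-bis(benzyloxy)phenyl]-5,7-bis(methoxymethoxy)-8-(4,4,5,5-tetramethyl-1,3,2-dioxaborolan-2-yl)-4H-chromen-4-one F10. Oxidation with NaBO3·4H2O in THF–water gives 2-[3,4-bis(benzyloxy)phenyl]-8-hydroxy-5,7-bis(methoxymethoxy)-4H-chromen-4-one F11, and benzylation (BnBr, K2CO3, DMF) gives 17.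

Step 11. Sulfation may be incomplete or spill over to the 5-OH, and material may be lost when the amphiphilic sulfate salt is separated from inorganic salts; the sulfate can also hydrolyse if the medium turns acidic.
Fallback (sets out from 18, returns at 19): the sulfate is installed as a neutral, chromatographable diester. 18 with 2,2,2-trichloroethyl chlorosulfate, Et3N and DMAP in THF gives 8-(benzyloxy)-2-[3,4-bis(benzyloxy)phenyl]-5-hydroxy-4-oxo-4H-chromen-7-yl 2,2,2-trichloroethyl sulfate F12. Reductive removal of the trichloroethyl group with Zn and HCO2NH4 in MeOH gives 19, which continues to step 12.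

## Further compounds

F1 | step 7 | 2-iodo-3,5-bis(methoxymethoxy)phenol | COCOc1cc(O)c(I)c(OCOC)c1
F2 | step 7 | 1,2-bis(benzyloxy)-4-ethynylbenzene | C#Cc1ccc(OCc2ccccc2)c(OCc2ccccc2)c1
F3 | step 2 | 3,5-bis(methoxymethoxy)phenyl N-isopropylcarbamate | CC(C)NC(=O)Oc1cc(OCOC)cc(OCOC)c1
F4 | step 2 | 3,5-bis(methoxymethoxy)-2-(trimethylsilyl)phenyl N-isopropylcarbamate | CC(C)NC(=O)Oc1cc(OCOC)cc(OCOC)c1[Si](C)(C)C
F5 | step 8 | 2-[3,4-bis(benzyloxy)phenyl]-5,7-dihydroxy-4H-chromen-4-one | O=c1cc(-c2ccc(OCc3ccccc3)c(OCc3ccccc3)c2)oc2cc(O)cc(O)c12
F6 | step 8 | 7-(allyloxy)-2-[3,4-bis(benzyloxy)phenyl]-5-hydroxy-4H-chromen-4-one | O=c1cc(-c2ccc(OCc3ccccc3)c(OCc3ccccc3)c2)oc2cc(OCC=C)cc(O)c12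
F7 | step 8 | 7-(allyloxy)-2-[3,4-bis(benzyloxy)phenyl]-5-hydroxy-4-oxo-4H-chromen-8-yl hydrogen sulfate | O=c1cc(-c2ccc(OCc3ccccc3)c(OCc3ccccc3)c2)oc2c(OS(=O)(=O)O)c(OCC=C)cc(O)c12
F8 | step 8 | 7-(allyloxy)-2-[3,4-bis(benzyloxy)phenyl]-5,8-dihydroxy-4H-chromen-4-one | O=c1cc(-c2ccc(OCc3ccccc3)c(OCc3ccccc3)c2)oc2c(O)c(OCC=C)cc(O)c12
F9 | step 8 | 7-(allyloxy)-8-(benzyloxy)-2-[3,4-bis(benzyloxy)phenyl]-5-hydroxy-4H-chromen-4-one | O=c1cc(-c2ccc(OCc3ccccc3)c(OCc3ccccc3)c2)oc2c(OCc3ccccc3)c(OCC=C)cc(O)c12
F10 | step 9 | 2-[3,4-bis(benzyloxy)phenyl]-5,7-bis(methoxymethoxy)-8-(4,4,5,5-tetramethyl-1,3,2-dioxaborolan-2-yl)-4H-chromen-4-one | O=c1cc(-c2ccc(OCc3ccccc3)c(OCc3ccccc3)c2)oc2c(B3OC(C)(C)C(C)(C)O3)c(OCOC)cc(OCOC)c12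
F11 | step 9 | 2-[3,4-bis(benzyloxy)phenyl]-8-hydroxy-5,7-bis(methoxymethoxy)-4H-chromen-4-one | O=c1cc(-c2ccc(OCc3ccccc3)c(OCc3ccccc3)c2)oc2c(O)c(OCOC)cc(OCOC)c12
F12 | step 11 | 8-(benzyloxy)-2-[3,4-bis(benzyloxy)phenyl]-5-hydroxy-4-oxo-4H-chromen-7-yl 2,2,2-trichloroethyl sulfate | O=c1cc(-c2ccc(OCc3ccccc3)c(OCc3ccccc3)c2)oc2c(OCc3ccccc3)c(OS(=O)(=O)OCC(Cl)(Cl)Cl)cc(O)c12
A1 | alternative 1 | pentacarbonyl[(benzyloxy){6-[3,4-bis(benzyloxy)phenyl]-4-oxo-4H-pyran-3-yl}methylidene]chromium | O=c1cc(-c2ccc(OCc3ccccc3)c(OCc3ccccc3)c2)occ1C(OCc1ccccc1)=[Cr](=C=O)(=C=O)(=C=O)(=C=O)=C=O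
A2 | alternative 1 | (ethynyloxy)triisopropylsilane | C#CO[Si](C(C)C)(C(C)C)C(C)C
A3 | alternative 1 | 5-(benzyloxy)-2-[3,4-bis(benzyloxy)phenyl]-8-hydroxy-7-(triisopropylsilyloxy)-4H-chromen-4-one | O=c1cc(-c2ccc(OCc3ccccc3)c(OCc3ccccc3)c2)oc2c(O)c(O[Si](C(C)C)(C(C)C)C(C)C)cc(OCc3ccccc3)c12
A4 | alternative 2 | 4-{6-[3,4-bis(benzyloxy)phenyl]-4-oxo-4H-pyran-2-yl}-4-hydroxy-3-(4-methoxybenzyloxy)cyclobut-2-en-1-one (racemic) | O=C1C=C(OCc2ccc(OC)cc2)C1(O)c1cc(=O)cc(-c2ccc(OCc3ccccc3)c(OCc3ccccc3)c2)o1
A5 | alternative 2 | 2-[3,4-bis(benzyloxy)phenyl]-5,8-dihydroxy-7-(4-methoxybenzyloxy)-4H-chromen-4-one | O=c1cc(-c2ccc(OCc3ccccc3)c(OCc3ccccc3)c2)oc2c(O)c(OCc3ccc(OC)cc3)cc(O)c12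
A6 | alternative 3 | 1-[4-(allyloxy)-2,5-dimethoxyphenyl]-3-[3,4-bis(benzyloxy)phenyl]propane-1,3-dione | O=C(CC(=O)c1ccc(OCc2ccccc2)c(OCc2ccccc2)c1)c1cc(OC)c(OCC=C)cc1OC
A7 | alternative 3 | 7-(allyloxy)-2-[3,4-bis(benzyloxy)phenyl]-5,8-dihydroxy-4H-chromen-4-one | O=c1cc(-c2ccc(OCc3ccccc3)c(OCc3ccccc3)c2)oc2c(O)c(OCC=C)cc(O)c12
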